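The violet, teal and ochre runs have one catalyst charge and start from 0.027 M, 0.036 M and 0.046 M of substrate, yet at 30.0 min they keep 5.30%, 5.90% and 6.60% of it, counting as substrate whatever is neither target nor isomer of the product. The fraction lost per minute thus changes little with the charge (pseudo-first-order). Blue, with 0.14 mM of free catalyst, keeps 21.0%. Elapsed time divided by the logarithm of charge over substrate left gives the substrate time constant: 11.0 min for ochre and 19.2 min for blue, stretching in step with the thinner free catalyst. We scale blue's to autumn: 22.4 min. Winter is nearly ochre.

| setting | violet | teal | ochre | blue | winter | autumn |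
|---|---|---|---|---|---|---|
| substrate | 0.027 M | 0.036 M | 0.046 M | 0.050 M | 0.050 M | 0.025 M |
| free catalyst | 0.25 mM | 0.25 mM | 0.25 mM | 0.14 mM | 0.25 mM | 0.12 mM |
| remark | run made earlier | run made earlier | run made earlier | run made earlier |  |  |
| time |  |  |  |  | 30 min | 60 min |

| run | time / min | target / % | isomer of the product / % |
|---|---|---|---|
| violet | 6.00 | 27.8 | 13.3 |
| violet | 12.0 | 28.4 | 37.0 |
| violet | 20.0 | 21.9 | 62.4 |
| violet | 25.0 | 17.6 | 72.7 |
| violet | 30.0 | 13.9 | 80.8 |
| teal | 2.50 | 15.6 | 3.0 |
| teal | 8.00 | 28.5 | 21.4 |
| teal | 15.0 | 26.5 | 45.8 |
| teal | 20.0 | 21.9 | 60.8 |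
| teal | 30.0 | 14.0 | 80.1 |
| ochre | 2.50 | 15.3 | 3.6 |
| ochre | 5.00 | 23.4 | 9.4 |
| ochre | 8.00 | 27.9 | 20.9 |
| ochre | 15.0 | 25.5 | 45.9 |
| ochre | 30.0 | 14.3 | 79.1 |
| blue | 6.00 | 17.4 | 7.7 |
| blue | 12.0 | 20.5 | 23.7 |
| blue | 20.0 | 20.3 | 43.7 |
| blue | 25.0 | 16.9 | 54.8 |
| blue | 30.0 | 15.5 | 63.5 |

(standard deviation of a reading: 0.5 percentage points)

- what was read earlier has a scatter of 0.5 percentage points, one standard deviation

- the winner by share of target in all that became target or isomer of the product; "neither" if no more than 2 percentage points parts them (winter / autumn / neither)
- share of target in all that became target or isomer of the product, winter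
- share of target in all that became target or isomer of the product, autumn

Now the run in slow motion. In the first instants substrate feeds target and isomer of the product lags: ochre at 2.50 min has 15.3% against 3.6%. In the middle, ochre's highest reading of target is 27.9% at 8.00 min, and by 15.0 min ochre reads 25.5% of target against 45.9% of the isomer. Target held divided by the isomer's rise per minute reads 7.48 min in ochre and 8.16 min in blue, so this clock does not follow the catalyst. For the end we reckon one way, from substrate to target to isomer. Winter and autumn reach nearly the same point on the substrate clock, with 6.89% left in autumn, but substrate time constant over target clock is 1.48 in winter and 2.75 in autumn. On this reckoning autumn's target trails its substrate at 3.94% of the charge, a one-way share of 4.23%. We take ochre's 15.3% for winter.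

The forecast says winter, with 15.3% and 8.6%; it stands above us on autumn, and of that number it warns: “This rests on the inferred reversibility.”

The flask gives 15.2% in winter and 8.50% in autumn, so winter has more.

    2 free catalyst ⇌ resting dimer, settled at all times (K = 1000 L mol⁻¹)
    target ⇌ isomer of the product (K = 16.0, k = 0.140 min⁻¹)
    substrate + free catalyst → catalyst intermediate (k = 520 L mol⁻¹ min⁻¹)
    catalyst intermediate → free catalyst + target (k = 69.0 min⁻¹)

Left for 600 min, autumn ends at 5.88%, above our one-way share. Autumn's substrate time constant gave 6.89% of substrate at 60 min, and the flask holds 5.0%. For the autumn charge read at 15 min, the same constant gives 51.2%, and that flask holds 49%.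

The readings were computed for substances that don't exist; the scatter is artificial.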